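**Remark (assumption).** The SMILES encodes (2S,3R,2''R,3''S). The two halves are mirror images, so the target is the meso, achiral diastereomer; "single enantiomer" is read as "this single diastereomer", and the route controls relative configuration only.

## The problem

The target is a 3,3''-biflavanone: two 7,4'-dihydroxyflavanone units joined through C3–C3'', so that O=C4–C3–C3''–C4''=O is a 2,3-disubstituted 1,4-diketone. Its two central carbons are adjacent tertiary stereocentres, each flanked by a benzylic ether stereocentre (C2, C2''). Both pyranone rings are 2,3-trans, and the halves are (2S,3R) and (2R,3S).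

Inside one ring, C2 can control C3, because a new bond at C3 enters anti to the C2 aryl group. Nothing in one half directs the other across C3–C3''. The meso isomer differs from its C2-symmetric diastereomer only in that a 2S half is paired with a 2R half, with C3 and C3'' in the unlike relation. A dimerisation of racemic material therefore gives pairing statistics, and a dimerisation of enantiopure material can only give the wrong series.

All four centres are labile. C3 and C3'' are enolisable, and the C3 enolate expels the O1 phenoxide (retro-oxa-Michael to a chalcone), which scrambles C2 as well. The O1–C2 bonds are p-alkoxybenzyl-type ethers, sensitive to one-electron oxidants and to hydrogenolysis. The centres must therefore be set kinetically and carried through near-neutral steps.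

The feature that opens the problem: if C4 and C4'' are also joined, C3–C4–C4''–C3'' is a cyclobutane-1,2-diol. That is the head-to-head [2+2] dimer of two flavanone enol C3=C4 bonds, whose O4 atoms one silicon atom can hold. The mirror symmetry of the meso target is the mirror symmetry of a syn sandwich of two enantiomeric 2H-chromene rings.

## Retrosynthesis

**11 ⇐ 10.** The four O–benzyl bonds are cut. Benzyl ethers are inert to silyl triflate, visible light, fluoride and Pb(IV), and come off by neutral hydrogenolysis. The forward step must not touch C3/C3'' or the O1–C2 bonds.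

**10 ⇐ 9 ⇐ 8.** This is a reconnection: the C4–C4'' bond is added. Diketone 10 becomes the glycol-cleavage product of cis-cyclobutane-1,2-diol 9, which is the desilylated form of silylene acetal 8. Against a direct C3–C3'' cut of 10, this turns an open-chain stereodiad next to two ketones into a ring-fusion problem, and keeps C3/C3'' non-enolisable until the last C–C operation. The forward cleavage is a two-electron process, driven by cyclobutane strain and formation of two aryl ketones, and does not involve C3/C3''.

**8 ⇐ 7.** C3–C3'' and C4–C4'' are cut together (retro-[2+2]). Silyl bis-enol ether 7 has no stereocentre at C3, C4, C3'' or C4'', and no bond between the halves except through silicon. The forward photocycloaddition must be head-to-head, syn, and exo for both aryl groups. A ground-state one-electron oxidative coupling of 7 would form the same C3–C3'' bond. It has no ring-closure constraint on the C3/C3'' relation, and it exposes the p-alkoxybenzyl O1–C2 ethers to the oxidant.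

**7 ⇐ 4 + 5.** The two Si–O bonds are cut. Pairing 2S with 2R becomes a matter of order of addition to i-Pr2Si(OTf)2, through enoxysilyl triflate 6. A racemate would give 7 and the homochiral silanes statistically.

**4, 5 ⇐ 2 + 3.** The C2–aryl bond is cut: enantioselective conjugate addition of boronic acid 3 to chromone 2. The two ligand antipodes give the two halves. Both antipodes are consumed, so nothing is wasted on an achiral target.

**2 ⇐ 1.** The O–benzyl bond is cut: benzylation of commercial 7-hydroxychromone 1.

## Roads not taken

**Alternative 1:** Cut C3–C3'' alone; forward step: oxidative dimerisation (Cu(II), Fe(III) or I2) of the lithium enolate A1 of the protected flavanone. This is the shortest route on paper. A1 is a β-aryloxy enolate and opens by E1cB. The intermolecular coupling cannot choose hetero- over homochiral partners: the racemate gives the meso compound 10 and the C2-symmetric diastereomer A2 statistically, and enantiopure A1 gives only A2. The product also sits in base, where all four centres can scramble. The chosen plan removes the pairing problem by a tether, sets C3/C3'' by ring fusion, and never exposes the diketone to base.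

**Alternative 2:** Cut both O1–C2 bonds; forward step: double 6-endo oxa-Michael cascade of the achiral bis-chalcone A3, closing both rings and creating all four stereocentres at once. Every centre would form under reversible conditions, and nothing in the structure favours the trans,trans-meso isomer over the trans,trans-C2 or cis,trans isomers. A3, a 2,3-diaroyl-1,4-diarylbutadiene with free ortho-phenols, needs its own multi-step synthesis. The chosen plan sets each centre kinetically by a named control element.

**Alternative 3:** Cut C3–C3'' as the σ-bond of a [3,3] shift; forward step: 3,4-diaza-Cope rearrangement of the N,N'-diacyl bis-ene-hydrazine A5, made from the mixed azine A4 of 4 and 5 (interrupted Piloty–Robinson), then hydrolysis of the 1,4-diimine. Both ring alkenes have C2 trans to nitrogen, so the chair transition state gives the like C3/C3'' relation (C2-symmetric series); the meso relation needs the boat. In heterochiral A5 the chair also forces one new bond syn to a C2 aryl group. The rearranged product normally closes to the pyrrole, which erases C3/C3''. The photocycloaddition reaches the unlike relation through its favoured geometry.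

Key step: step 5

## Route

Step 1
Reactants: 1 7-hydroxy-4H-chromen-4-one
Product: 2 7-(benzyloxy)-4H-chromen-4-one
Conditions: BnBr, K2CO3, acetone, reflux
Reagents that add atoms: benzyl bromide, BrCc1ccccc1
Why: Williamson etherification of the acidic 7-OH with a carbonate base that does not open the pyrone ring; no stereocentre is involved.

Step 2
Reactants: 2 7-(benzyloxy)-4H-chromen-4-one; 3 [4-(benzyloxy)phenyl]boronic acid
Product: 4 (2S)-7-(benzyloxy)-2-[4-(benzyloxy)phenyl]-2,3-dihydro-4H-chromen-4-one
Conditions: Pd(OCOCF3)2 (5 mol %), (R)-t-BuPyOx (6 mol %), NH4PF6, H2O, ClCH2CH2Cl, 60 °C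
Reagents that add atoms: none
Why: Pd(II)/pyridine-oxazoline-catalysed enantioselective conjugate addition of an arylboronic acid to a chromone (aryl-Pd insertion into C2=C3, then protonation of the Pd enolate); C2 is set by the ligand, and if the sense of induction is opposite to that written, steps 2 and 3 simply exchange product numbers, since both antipodes are needed.

Step 3
Reactants: 2 7-(benzyloxy)-4H-chromen-4-one; 3 [4-(benzyloxy)phenyl]boronic acid
Product: 5 (2R)-7-(benzyloxy)-2-[4-(benzyloxy)phenyl]-2,3-dihydro-4H-chromen-4-one
Conditions: Pd(OCOCF3)2 (5 mol %), (S)-t-BuPyOx (6 mol %), NH4PF6, H2O, ClCH2CH2Cl, 60 °C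
Reagents that add atoms: none
Why: The mirror-image run of step 2 with the antipodal ligand; C2 is set by the ligand.

Step 4
Reactants: 4 (2S)-7-(benzyloxy)-2-[4-(benzyloxy)phenyl]-2,3-dihydro-4H-chromen-4-one; 5 (2R)-7-(benzyloxy)-2-[4-(benzyloxy)phenyl]-2,3-dihydro-4H-chromen-4-one
Product: 7 meso silyl bis-enol ether {[(2S)-7-(benzyloxy)-2-[4-(benzyloxy)phenyl]-2H-chromen-4-yl]oxy}{[(2R)-7-(benzyloxy)-2-[4-(benzyloxy)phenyl]-2H-chromen-4-yl]oxy}di(propan-2-yl)silane, via enoxysilyl triflate 6 (not isolated)
Conditions: i-Pr2Si(OTf)2 (1.0 equiv), Et3N, CH2Cl2, −78 °C, slow addition of 4; then 5 (1.0 equiv), −78 → 0 °C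
Reagents that add atoms: di(propan-2-yl)silanediyl bis(trifluoromethanesulfonate), CC(C)[Si](OS(=O)(=O)C(F)(F)F)(OS(=O)(=O)C(F)(F)F)C(C)C
Why: Soft enolisation (silyl triflate/amine silyl enol ether formation) avoids a free β-aryloxy enolate and so avoids E1cB opening of the pyranone; the second triflate of 6 is more hindered and less electrophilic than the first, so adding 4 first and 5 second should pair 2S with 2R; C2 is untouched and no new stereocentre forms.

Step 5
Reactants: 7 meso silyl bis-enol ether
Product: 8 (2S,3R,4S,2''R,3''S,4''R)-configured cis-syn-cis head-to-head cyclobutane (ring atoms C3, C4, C4'', C3'') of the two 7-(benzyloxy)-2-[4-(benzyloxy)phenyl]chromane units, with O4 and O4'' bridged by Si(i-Pr)2 as a 1,3-dioxa-2-silolane; H3, H3'' and both oxygens on one face, both benzopyran rings on the other, both C2 aryl groups exo; meso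
Conditions: 2-isopropylthioxanthone (10 mol %), 405 nm LEDs, degassed PhMe (0.005 M), 0 °C
Reagents that add atoms: none
Why: Proposed new method: triplet energy transfer from the thioxanthone to one 4-silyloxy-2H-chromene (an α-oxygenated styrene held planar by its ring, so the triplet cannot decay by twisting) gives a 1,2-diradicaloid whose C3 end adds to C3'' of the ground-state partner (7-endo closure through C3–C4–O–Si–O–C4''–C3''), and the resulting triplet 1,4-diradical, benzylic and α-oxygenated at C4 and C4'', closes C4–C4'' after intersystem crossing, forming the cyclobutane and the five-membered dioxasilolane together. The closest known reactions are the sensitised head-to-head [2+2] photodimerisation of 2H-chromenes and 1,2-dihydronaphthalenes and the intramolecular visible-light [2+2] cycloaddition of tethered styrenes; a silyl bis-enol ether has not been used as the diene. Head-to-head regiochemistry is fixed by the three-atom O–Si–O link between C4 and C4''. The two oxygens must be cis on the cyclobutane (five-membered silolane) and each benzopyran must be cis-fused to the four-membered ring (a trans-fused benzo-bicyclo[4.2.0] system is prohibitively strained), so C2 and C2'' end on one face and H3 and H3'' on the other: C3, C4, C4'' and C3'' are set by ring constraints, with C3/C3'' in the unlike (meso) relation, and a diradical with the other C3/C3'' relation cannot close and should cleave back to 7. On each chromene the new bonds form anti to the C2 aryl group (1,2-induction), and because 7 holds one 2S and one 2R ring, both aryl groups are exo in the mirror-symmetric syn sandwich. The step needs intramolecular to beat intermolecular addition (high dilution) and energy transfer to beat electron transfer and direct excitation (non-polar solvent, 405 nm where 7 does not absorb, which also avoids photochromic opening of the O1–C2 bond); 8 has lost the styrene chromophore and should not be re-excited.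

Step 6
Reactants: 8 silylene-bridged cyclobutane
Product: 9 (2S,3R,4S,2''R,3''S,4''R)-cis-cyclobutane-4,4''-diol: 8 with the Si(i-Pr)2 bridge replaced by two OH groups; meso
Conditions: TBAF (2.2 equiv), AcOH (2.2 equiv), THF, 0 °C
Reagents that add atoms: none
Why: Fluoride cleavage of a strained five-membered dialkylsilylene acetal, buffered with acetic acid so the ditertiary benzylic diol sees neither alkoxide base nor strong acid; no C–O or C–C bond is touched, so all six stereocentres are retained.

Step 7
Reactants: 9 cis-cyclobutane-4,4''-diol
Product: 10 (2S,3R,2''R,3''S)-7,7''-bis(benzyloxy)-2,2''-bis[4-(benzyloxy)phenyl]-[3,3''-bichromane]-4,4''-dione (meso)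
Conditions: Pb(OAc)4 (1.1 equiv), CH2Cl2–pyridine, −20 → 0 °C
Reagents that add atoms: none
Why: Criegee glycol cleavage through a cyclic lead(IV) diester, for which a cis-1,2-diol on a cyclobutane is ideally disposed, driven by release of ring strain and formation of two aryl ketones; the C4/C4'' stereocentres vanish, C3 and C3'' are not involved and keep the unlike relation, and the pyridine-buffered medium should not enolise the product.

Step 8
Reactants: 10 tetra-O-benzyl biflavanone
Product: 11 (2S,3R,2''R,3''S)-7,7''-dihydroxy-2,2''-bis(4-hydroxyphenyl)-[3,3''-bichromane]-4,4''-dione (meso; CNP0231820.1)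
Conditions: H2 (1 atm), 10% Pd/C, THF–MeOH, rt
Reagents that add atoms: none
Why: Heterogeneous hydrogenolysis of four aryl benzyl ethers under neutral conditions, which leaves the enolisable C3/C3'' centres alone; the reaction is stopped at four equivalents of uptake to spare the benzylic O1–C2 bonds.

## Compound list

1 | 7-hydroxy-4H-chromen-4-one | O=c1ccoc2cc(O)ccc12 | starting material
2 | 7-(benzyloxy)-4H-chromen-4-one | O=c1ccoc2cc(OCc3ccccc3)ccc12 | intermediate
3 | [4-(benzyloxy)phenyl]boronic acid | OB(O)c1ccc(OCc2ccccc2)cc1 | starting material
4 | (2S)-7-(benzyloxy)-2-[4-(benzyloxy)phenyl]-2,3-dihydro-4H-chromen-4-one | O=C1C[C@@H](c2ccc(OCc3ccccc3)cc2)Oc2cc(OCc3ccccc3)ccc12 | intermediate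
5 | (2R)-7-(benzyloxy)-2-[4-(benzyloxy)phenyl]-2,3-dihydro-4H-chromen-4-one | O=C1C[C@H](c2ccc(OCc3ccccc3)cc2)Oc2cc(OCc3ccccc3)ccc12 | intermediate
6 | {[(2S)-7-(benzyloxy)-2-[4-(benzyloxy)phenyl]-2H-chromen-4-yl]oxy}di(propan-2-yl)silyl trifluoromethanesulfonate | CC(C)[Si](OC1=C[C@@H](c2ccc(OCc3ccccc3)cc2)Oc2cc(OCc3ccccc3)ccc12)(OS(=O)(=O)C(F)(F)F)C(C)C | intermediate (not isolated)
7 | {[(2S)-7-(benzyloxy)-2-[4-(benzyloxy)phenyl]-2H-chromen-4-yl]oxy}{[(2R)-7-(benzyloxy)-2-[4-(benzyloxy)phenyl]-2H-chromen-4-yl]oxy}di(propan-2-yl)silane (meso) | CC(C)[Si](OC1=C[C@@H](c2ccc(OCc3ccccc3)cc2)Oc2cc(OCc3ccccc3)ccc12)(OC1=C[C@H](c2ccc(OCc3ccccc3)cc2)Oc2cc(OCc3ccccc3)ccc12)C(C)C | intermediate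
8 | (2S,3R,4S,2''R,3''S,4''R) cis-syn-cis head-to-head cyclobutane of two 7-(benzyloxy)-2-[4-(benzyloxy)phenyl]chromane units (C3–C3'' and C4–C4'' bonded), O4/O4'' bridged by Si(i-Pr)2; meso | CC(C)[Si]1(C(C)C)O[C@]23c4ccc(OCc5ccccc5)cc4O[C@H](c4ccc(OCc5ccccc5)cc4)[C@H]2[C@H]2[C@H](c4ccc(OCc5ccccc5)cc4)Oc4cc(OCc5ccccc5)ccc4[C@@]32O1 | intermediate
9 | (2S,3R,4S,2''R,3''S,4''R) cis-cyclobutane-4,4''-diol (8 without the silylene bridge); meso | O[C@]12c3ccc(OCc4ccccc4)cc3O[C@H](c3ccc(OCc4ccccc4)cc3)[C@H]1[C@H]1[C@H](c3ccc(OCc4ccccc4)cc3)Oc3cc(OCc4ccccc4)ccc3[C@@]21O | intermediate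
10 | (2S,3R,2''R,3''S)-7,7''-bis(benzyloxy)-2,2''-bis[4-(benzyloxy)phenyl]-[3,3''-bichromane]-4,4''-dione (meso) | O=C1c2ccc(OCc3ccccc3)cc2O[C@H](c2ccc(OCc3ccccc3)cc2)[C@H]1[C@@H]1C(=O)c2ccc(OCc3ccccc3)cc2O[C@H]1c1ccc(OCc2ccccc2)cc1 | intermediate
11 | (2S,3R,2''R,3''S)-7,7''-dihydroxy-2,2''-bis(4-hydroxyphenyl)-[3,3''-bichromane]-4,4''-dione (meso) | O=C1c2ccc(O)cc2O[C@H](c2ccc(O)cc2)[C@H]1[C@@H]1C(=O)c2ccc(O)cc2O[C@H]1c1ccc(O)cc1 | target

## Step count and risks

Total: 8 steps (steps 2 and 3 are the same reaction run with the two ligand antipodes). Longest linear sequence: 7 steps (1 → 2 or 3 → 4 → 5 → 6 → 7 → 8).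

**Step 5 (key step, proposed new method).** The most likely failure is that the 1,4-diradical cleaves back to 7 far more often than it closes. Slow side processes would then take over: hydrogen abstraction by the sensitiser triplet from the doubly activated C2–H, or single-electron oxidation of the electron-rich enol ether. A second failure mode is bond formation syn to one C2 aryl group, which would give a cis,trans-configured adduct.
Fallback (known chemistry): from 7, one-electron oxidation of the silyl bis-enol ether with ceric ammonium nitrate and NaHCO3 in MeCN–EtCN at −30 °C. The C3–C3'' bond should form intramolecularly through the silicon-tethered seven-membered transition state, and silicon is lost on work-up. This returns directly to 10; 8 and 9 are bypassed. Pairing is still heterochiral by the tether, and each bond should still form anti to its own aryl group, which together give the meso relation. The ring-closure filter is lost and the p-alkoxybenzyl-type O1–C2 ethers meet the oxidant, which is why this is the fallback and not the plan.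

**Step 4.** Double displacement at silicon by the first ketone, or acid-catalysed redistribution of enoxy groups between silicon centres, would degrade controlled pairing to statistics. Triflate-promoted opening of the pyranone is a further risk.
Fallback: from 4 and 5, give up the order of addition. A 1:1 mixture of 4 and 5 is silylated with 0.5 equiv of the ditriflate, giving 7 together with the homochiral silane bis{[(2S)-7-(benzyloxy)-2-[4-(benzyloxy)phenyl]-2H-chromen-4-yl]oxy}di(propan-2-yl)silane F1 and its 2R,2R antipode. The diastereomers are separated on Et3N-deactivated silica, or the mixture is irradiated and separated after step 5, since only 7 can place both aryl groups exo. F1 is cleaved with TBAF/AcOH back to 4 and 5 and recycled. The route is rejoined at 7.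

**Step 2 (and its mirror, step 3).** The donor-substituted chromone is a weaker acceptor, so low turnover of the cationic Pd(II) catalyst and competing protodeboronation of the electron-rich boronic acid are possible. Incomplete enantioselectivity would appear later as homochiral silane, a diastereomeric impurity.
Fallback: from 2 and 3, Rh(I)-catalysed 1,4-addition without a chiral ligand ([Rh(cod)OH]2, dioxane–H2O) gives racemic 7-(benzyloxy)-2-[4-(benzyloxy)phenyl]chroman-4-one F2. Preparative chromatography on a chiral stationary phase separates it into 4 and 5. Both antipodes are consumed, so the resolution discards nothing. The route is rejoined at 4 and 5.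

**Step 7.** Slow formation of the cyclic lead(IV) diester at the hindered ditertiary diol would leave time for ionisation of the electron-rich tertiary benzylic alcohol and pinacol-type ring contraction.
Fallback: from 9, alkoxy-radical β-scission (PhI(OAc)2, I2, visible light, NaHCO3, CH2Cl2, 0 °C). An oxygen-centred radical at C4 cleaves the strained C4–C4'' bond, and the resulting α-hydroxybenzyl radical is oxidised to the second ketone. This needs only one free hydroxyl and no cyclic ester, and returns to 10.

**Step 8.** Hydrogenolytic cleavage of the benzylic O1–C2 bonds (ring opening) could compete if debenzylation is slow and exposure long.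
Fallback: from 10, non-reductive Lewis-acid debenzylation with BCl3 and pentamethylbenzene as cation scavenger in CH2Cl2 at −78 °C, returning to 11.

## Further compounds

F0 | step 5 | none | none
F1 | step 4 | bis{[(2S)-7-(benzyloxy)-2-[4-(benzyloxy)phenyl]-2H-chromen-4-yl]oxy}di(propan-2-yl)silane (formed with its 2R,2R antipode) | CC(C)[Si](OC1=C[C@@H](c2ccc(OCc3ccccc3)cc2)Oc2cc(OCc3ccccc3)ccc12)(OC1=C[C@@H](c2ccc(OCc3ccccc3)cc2)Oc2cc(OCc3ccccc3)ccc12)C(C)C
F2 | step 2 | racemic 7-(benzyloxy)-2-[4-(benzyloxy)phenyl]-2,3-dihydro-4H-chromen-4-one | O=C1CC(c2ccc(OCc3ccccc3)cc2)Oc2cc(OCc3ccccc3)ccc12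
F0 | step 7 | none | none
F0 | step 8 | none | none
A1 | alternative 1 | lithium (2S)-7-(benzyloxy)-2-[4-(benzyloxy)phenyl]-2H-chromen-4-olate | [Li+].[O-]C1=C[C@@H](c2ccc(OCc3ccccc3)cc2)Oc2cc(OCc3ccccc3)ccc12
A2 | alternative 1 | (2S,3R,2''S,3''R)-7,7''-bis(benzyloxy)-2,2''-bis[4-(benzyloxy)phenyl]-[3,3''-bichromane]-4,4''-dione (C2-symmetric diastereomer) | O=C1c2ccc(OCc3ccccc3)cc2O[C@H](c2ccc(OCc3ccccc3)cc2)[C@H]1[C@H]1C(=O)c2ccc(OCc3ccccc3)cc2O[C@@H]1c1ccc(OCc2ccccc2)cc1
A3 | alternative 2 | (2E,3E)-1,4-bis[4-(benzyloxy)-2-hydroxyphenyl]-2,3-bis[4-(benzyloxy)benzylidene]butane-1,4-dione | O=C(c1ccc(OCc2ccccc2)cc1O)/C(=C/c1ccc(OCc2ccccc2)cc1)/C(=C\c1ccc(OCc2ccccc2)cc1)C(=O)c1ccc(OCc2ccccc2)cc1O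
A4 | alternative 3 | mixed azine of 4 and 5: 1-[(2S)-flavan-4-ylidene]-2-[(2R)-flavan-4-ylidene]hydrazine, each flavan unit carrying 7-benzyloxy and 4'-benzyloxy groups | C1(=NN=C2C[C@H](c3ccc(OCc4ccccc4)cc3)Oc3cc(OCc4ccccc4)ccc23)C[C@@H](c2ccc(OCc3ccccc3)cc2)Oc2cc(OCc3ccccc3)ccc12
A5 | alternative 3 | N,N'-diacetyl-N-[(2S)-7-(benzyloxy)-2-[4-(benzyloxy)phenyl]-2H-chromen-4-yl]-N'-[(2R)-7-(benzyloxy)-2-[4-(benzyloxy)phenyl]-2H-chromen-4-yl]hydrazine | CC(=O)N(C1=C[C@@H](c2ccc(OCc3ccccc3)cc2)Oc2cc(OCc3ccccc3)ccc12)N(C(C)=O)C1=C[C@H](c2ccc(OCc3ccccc3)cc2)Oc2cc(OCc3ccccc3)ccc12
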